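**Overview**

1. Cuts: after the fourteen benzyl ethers, the middle pyran is opened in one retro-[4+2] at C4(middle)–C8(bottom), C3–C4 and O1–C2 (C2–H traced back to a silyl ketal). Next come the O3(top)–Si–O(enol) tether and C4(top)–C8(middle), and ring A of the middle unit is traced back to cyclohexane-1,3-dione.
2. Enabling feature: ring A of the middle unit carries C4 of the top unit on its C8, beside C8a–O1. O3 of the top unit is therefore within one silicon atom of middle C2 (O3–C3–C4–C8–C8a–O1–C2), and C4a/C4 with C8a/O1 of the same ring form an o-quinone methide. The all-cis C2/C3/C4 pyran is what an endo addition of a Z-enol ether gives; a Friedel–Crafts union would go to C6 and give 3,4-trans.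
3. Forward: top chroman from (+)-dihydrorobinetin (C3 inverted) → C4 alkylation by cyclohexane-1,3-dione → aromatisation, ortho-formylation (C4 of the middle unit), O-Boc → silicon tether to the Z-enol ether carrying ring B, C2 and C3 of the middle unit → one-pot union with 8-lithio-epicatechin and closure of the middle pyran → ketal reduction, tether removal, hydrogenolysis.
4. Stereochemistry: top C2 from dihydrorobinetin, top C3 by bulky-hydride reduction of the 3-ketone, top C4 by anti attack on the C4 cation. Middle C3/C4 come from the tethered endo cycloaddition (relayed from top C3/C4), middle C2 from hydride addition anti to 3-OBn/4-aryl, and bottom C2/C3 from (−)-epicatechin.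

Key step: step 22

Remarks:
- Bn = benzyl, TBS = tert-butyldimethylsilyl, Boc = tert-butoxycarbonyl, Ar = 3,4,5-tris(benzyloxy)phenyl. Flavan numbering is used. "Top" is the 5-deoxy unit whose C4 bears the next ring, "middle" the unit built in step 22, "bottom" the epicatechin unit.
- "Top flavan-4-yl" means (2R,3R)-7-benzyloxy-2-Ar-chroman-4-yl with the stated 3-O substituent and the C4 bond trans to O3.
- Assumption: compounds 3–7 are carried as C4 epimer mixtures (drawn as the expected main epimer), since C4 becomes a cation in step 7. The carbinol carbon of 32 and 33 forms as a mixture and becomes planar in 34.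

**Route**

Step 1
Reactants: 1 (+)-dihydrorobinetin
Product: 2 (2R,3R)-7-benzyloxy-3-hydroxy-2-Ar-chroman-4-one
Conditions: BnBr (4.4 equiv), K2CO3, DMF, 0 °C → rt, argon
Reagents that add atoms: benzyl bromide, BrCc1ccccc1
Why: Williamson etherification in which K2CO3 deprotonates only the four phenols, the α-ketol hydroxyl stays free, and C2/C3 should not be disturbed at room temperature.

Step 2
Reactants: 2 (2R,3R)-7-benzyloxy-3-hydroxy-2-Ar-chroman-4-one
Product: 3 (2R,3S,4R)-7-benzyloxy-2-Ar-chromane-3,4-diol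
Conditions: NaBH4, MeOH–THF, 0 °C
Reagents that add atoms: none
Why: Borohydride reduction of the aryl ketone, expected to give mainly the 3,4-trans diol; the new C4 centre needs no control because it is ionised in step 7.

Step 3
Reactants: 3 (2R,3S,4R)-7-benzyloxy-2-Ar-chromane-3,4-diol
Product: 4 (2R,3S,4R)-7-benzyloxy-4-methoxy-2-Ar-chroman-3-ol
Conditions: camphorsulfonic acid (cat.), MeOH–CH2Cl2, 0 °C → rt
Reagents that add atoms: methanol, CO
Why: Acid-catalysed SN1 etherification in which only the 4-OH, benzylic to a ring with donor oxygens ortho (O1) and para (7-OBn), is exchanged for methoxy, leaving the 3-OH as the single free hydroxyl.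

Step 4
Reactants: 4 (2R,3S,4R)-7-benzyloxy-4-methoxy-2-Ar-chroman-3-ol
Product: 5 (2R,4R)-7-benzyloxy-4-methoxy-2-Ar-chroman-3-one
Conditions: Dess–Martin periodinane, NaHCO3, CH2Cl2, 0 °C → rt
Reagents that add atoms: none
Why: Dess–Martin oxidation of the secondary alcohol under buffered, non-enolising conditions, under which a flavan-3-one is expected to keep its C2 configuration.

Step 5
Reactants: 5 (2R,4R)-7-benzyloxy-4-methoxy-2-Ar-chroman-3-one
Product: 6 (2R,3R,4R)-7-benzyloxy-4-methoxy-2-Ar-chroman-3-ol (2,3-cis)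
Conditions: LiBH(s-Bu)3, THF, −78 °C; then H2O
Reagents that add atoms: none
Why: Substrate-controlled hydride reduction in which the bulky LiBH(s-Bu)3 attacks the ketone from the face away from the 2-aryl group (and the cis 4-OMe of the main epimer), setting C3 as R with the hydroxyl cis to the aryl group, the usual oxidation–reduction inversion of 2,3-trans flavan-3-ols.

Step 6
Reactants: 6 (2R,3R,4R)-7-benzyloxy-4-methoxy-2-Ar-chroman-3-ol
Product: 7 3-O-TBS ether of 6
Conditions: TBSCl, imidazole, DMAP (cat.), DMF, rt → 40 °C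
Reagents that add atoms: tert-butyldimethylsilyl chloride, CC(C)(C)[Si](C)(C)Cl
Why: Silyl ether formation with the chloride and imidazole, chosen over a Lewis-acidic silyl triflate that could ionise the 4-OMe; the bulky silyl ether later shields one face of C4.

Step 7
Reactants: 7 3-O-TBS ether of 6; 8 cyclohexane-1,3-dione
Product: 9 2-(top flavan-4-yl)cyclohexane-1,3-dione (3-OTBS)
Conditions: 8 (3 equiv), Me3SiOTf (0.2 equiv), CH2Cl2–MeCN, −40 → 0 °C
Reagents that add atoms: none
Why: Lewis-acid-catalysed SN1 benzylation of a cyclic 1,3-dione in which the 4-OMe ionises to the O1/7-OBn-stabilised cation and the dione enol captures it at its C2 (O-alkylation is reversible under the acid) from the face anti to the pseudo-axial 3-OTBS, setting top C4 with the 3,4-trans relation.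

Step 8
Reactants: 9 2-(top flavan-4-yl)cyclohexane-1,3-dione (3-OTBS)
Product: 10 3-benzyloxy-2-(top flavan-4-yl)cyclohex-2-en-1-one (3-OTBS)
Conditions: BnBr, Cs2CO3, DMF, rt
Reagents that add atoms: benzyl bromide, BrCc1ccccc1
Why: O-alkylation of the cesium enolate of a 2-substituted cyclic 1,3-dione, with C-alkylation blocked by the bulky flavanyl group on C2 and a single vinylogous ester formed because the dione is symmetric.

Step 9
Reactants: 10 3-benzyloxy-2-(top flavan-4-yl)cyclohex-2-en-1-one (3-OTBS)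
Product: 12 3-benzyloxy-2-(top flavan-4-yl)phenol (3-OTBS), via 3-benzyloxy-2-(top flavan-4-yl)cyclohexa-2,5-dienone 11 (not isolated)
Conditions: LiN(i-Pr)2, THF, −78 °C; then PhS(Cl)=N-t-Bu, −78 °C → rt
Reagents that add atoms: none
Why: Mukaiyama dehydrogenation in which kinetic deprotonation at the α'-CH2 of the vinylogous ester, S-sulfinimidoylation and syn-elimination give dienone 11, whose tautomerisation to the monobenzyl resorcinol is driven by aromatisation.

Step 10
Reactants: 12 3-benzyloxy-2-(top flavan-4-yl)phenol (3-OTBS); 13 paraformaldehyde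
Product: 14 4-benzyloxy-2-hydroxy-3-(top flavan-4-yl)benzaldehyde (3-OTBS)
Conditions: MgCl2, Et3N, (CH2O)n, THF, reflux
Reagents that add atoms: none
Why: Casnati–Skattebøl ortho-formylation in which the magnesium phenoxide delivers formaldehyde only ortho to the hydroxyl, whose single free ortho carbon is the future C4a, and a second formaldehyde oxidises the salicyl alcohol by hydride transfer.

Step 11
Reactants: 14 4-benzyloxy-2-hydroxy-3-(top flavan-4-yl)benzaldehyde (3-OTBS)
Product: 15 4-benzyloxy-2-hydroxy-3-(top flavan-4-yl)benzaldehyde (top 3-OH free)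
Conditions: Bu4NF, THF, 0 °C → rt
Reagents that add atoms: none
Why: Fluoride-induced desilylation, to which the aldehyde, the benzyl ethers and the C4–aryl bond are inert.

Step 12
Reactants: 15 4-benzyloxy-2-hydroxy-3-(top flavan-4-yl)benzaldehyde (top 3-OH free)
Product: 16 tert-butyl aryl carbonate of 15 (O-Boc salicylaldehyde, top 3-OH free)
Conditions: Boc2O (1.1 equiv), i-Pr2NEt, DMAP (2 mol %), CH2Cl2, 0 °C
Reagents that add atoms: di-tert-butyl dicarbonate, CC(C)(C)OC(=O)OC(=O)OC(C)(C)C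
Why: Chemoselective acyl transfer in which the acidic, aldehyde-conjugated phenol is acylated under amine base much faster than the hindered secondary 3-OH, as in the usual preparation of O-Boc salicylaldehydes.

Step 13
Reactants: 17 5-bromo-1,2,3-trimethoxybenzene
Product: 18 5-bromobenzene-1,2,3-triol
Conditions: BBr3, CH2Cl2, −78 °C → rt; then H2O
Reagents that add atoms: none
Why: Lewis-acid cleavage of the three aryl methyl ethers with BBr3, to which the aryl bromide is inert.

Step 14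
Reactants: 18 5-bromobenzene-1,2,3-triol
Product: 19 5-bromo-1,2,3-tris(benzyloxy)benzene
Conditions: BnBr, K2CO3, DMF, rt, argon
Reagents that add atoms: benzyl bromide, BrCc1ccccc1
Why: Williamson etherification of the three phenols, run under argon because the bromopyrogallol is air-sensitive.

Step 15
Reactants: 20 benzyloxyacetyl chloride
Product: 21 2-benzyloxy-N-methoxy-N-methylacetamide
Conditions: MeNH(OMe)·HCl, Et3N, CH2Cl2, 0 °C
Reagents that add atoms: N,O-dimethylhydroxylamine hydrochloride, CNOC.Cl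
Why: Amide formation from an acid chloride, giving the Weinreb amide.

Step 16
Reactants: 19 5-bromo-1,2,3-tris(benzyloxy)benzene; 21 2-benzyloxy-N-methoxy-N-methylacetamide
Product: 23 2-benzyloxy-1-Ar-ethanone, via 3,4,5-tris(benzyloxy)phenyllithium 22 (not isolated)
Conditions: n-BuLi, THF, −78 °C; then 21, −78 → 0 °C; then H2O
Reagents that add atoms: none
Why: Bromine–lithium exchange followed by Weinreb ketone synthesis, in which N-methoxy chelation stops the addition at the ketone stage.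

Step 17
Reactants: 23 2-benzyloxy-1-Ar-ethanone
Product: 25 (Z)-2-benzyloxy-1-Ar-ethenyl chlorodiisopropylsilyl ether, via lithium Z-enolate 24 (not isolated)
Conditions: LiN(SiMe3)2, THF, −78 °C; then i-Pr2SiCl2 (5 equiv), −78 → 0 °C; volatiles removed in vacuo
Reagents that add atoms: dichlorodiisopropylsilane, CC(C)[Si](Cl)(Cl)C(C)C
Why: Enolate O-silylation in which the α-benzyloxy ketone gives the lithium-chelated Z-enolate 24 (O–Li bridged to OBn), which fixes the Z geometry, and a large excess of the dichlorosilane ensures monosubstitution.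

Step 18
Reactants: 16 O-Boc salicylaldehyde (top 3-OH free); 25 (Z)-chlorodiisopropylsilyl enol ether
Product: 26 tethered precursor: 16 with top O3 joined through Si(i-Pr)2 to the enol oxygen of (Z)-ArC(O)=CH(OBn)
Conditions: 25 (1.5 equiv), imidazole, DMF–CH2Cl2, 0 °C → rt
Reagents that add atoms: none
Why: Silyl ether formation between the only free hydroxyl of 16 and the chlorosilane, the standard way to assemble a mixed diisopropylsilaketal tether.

Step 19
Reactants: 27 (−)-epicatechin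
Product: 28 5,7,3',4'-tetra-O-benzylepicatechin
Conditions: BnBr, K2CO3, DMF, 0 °C → rt, argon
Reagents that add atoms: benzyl bromide, BrCc1ccccc1
Why: Williamson etherification of the four phenols, with K2CO3 leaving the 3-OH free.

Step 20
Reactants: 28 5,7,3',4'-tetra-O-benzylepicatechin
Product: 29 8-bromo-5,7,3',4'-tetra-O-benzylepicatechin
Conditions: NBS, CH2Cl2, −78 °C → rt
Reagents that add atoms: N-bromosuccinimide, O=C1CCC(=O)N1Br
Why: Electrophilic aromatic bromination, which in the benzylated phloroglucinol ring takes place at C8 (flanked by O1 and 7-OBn) in preference to C6.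

Step 21
Reactants: 29 8-bromo-5,7,3',4'-tetra-O-benzylepicatechin
Product: 30 8-bromo-3,5,7,3',4'-penta-O-benzylepicatechin
Conditions: NaH, BnBr, DMF, 0 °C → rt
Reagents that add atoms: benzyl bromide, BrCc1ccccc1
Why: Williamson etherification of the secondary alkoxide, which leaves the aryl bromide and both stereocentres untouched.

Step 22
Reactants: 30 8-bromo-3,5,7,3',4'-penta-O-benzylepicatechin; 26 tethered precursor
Product: 35 bridged silaketal cycloadduct (middle pyran closed; middle C2 a silyl ketal tied to top O3 by Si(i-Pr)2; ketal O–Si oxygen cis to 3-OBn and to the 4-(epicatechin-8-yl) group; middle C4 S), via 8-lithio-penta-O-benzylepicatechin 31 (not isolated), via lithium carbinolate adduct 32 (not isolated), via Boc-shifted lithium phenoxide 33 (not isolated), via E-o-quinone methide 34 (not isolated)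
Conditions: 30 (1.05 equiv), t-BuLi (2.1 equiv), Et2O–THF, −78 °C; then 26, −78 °C; then MgBr2·OEt2 (1.5 equiv), −78 °C → rt
Reagents that add atoms: none
Why: Proposed new method: aryllithium 31 adds to the aldehyde of 26, alkoxide 32 takes over the Boc group through a six-membered transition state to give phenoxide 33, MgBr2 then drives loss of tert-butyl carbonate to the E-o-quinone methide 34, and the tethered Z-enol ether adds to it in an asynchronous inverse-electron-demand [4+2] reaction in which the OBn-bearing carbon first bonds to the methide carbon and O1 then collapses onto the aryl- and silyloxy-stabilised C2 cation. The closest known reaction types are the organometallic-triggered o-quinone methide cascade of O-Boc salicylaldehydes with endo-selective hetero-Diels–Alder trapping by simple enol ethers, and temporary-silicon-tethered Diels–Alder reactions; joining the two on an enol ether that carries oxygen on both carbons and an aryl group has no precedent. Two rings close: the middle pyran by the [4+2] event (C3–C4 bond through an eleven-membered tethered array, then 6-exo-trig attack of O1 on C2) and, through the same O1–C2 bond, the nine-membered silaketal ring Si–O3(top)–C3–C4–C8–C8a–O1–C2–O. Middle C4 (S) is set by the face of the planar methide, because with H4 of the top unit lying in the ring plane toward the 7-OBn group the R-configured top C4 holds O3 and its silicon next to the methide oxygen on one face only; middle C3 is set by the endo orientation that the short tether imposes on the silyloxy group, which through the Z-alkene places OBn endo and therefore cis to the outward-pointing aryl group on C4; the ketal carbon C2 follows from suprafacial addition (silyloxy cis to OBn). The step needs regio-, facial and endo selectivity and a rate that outruns dimerisation of a methide slowed by its 7-OBn donor: regiochemistry is secured by the cation-stabilising aryl and silyloxy groups on the carbon that meets O1, face and endo orientation by the tether, and rate by intramolecularity at a 1:1 ratio of partners. The methide carbon carries only an aryl group and hydrogen, so it cannot escape by tautomerising to a styrene.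

Step 23
Reactants: 35 bridged silaketal cycloadduct
Product: 36 all-cis middle flavan (middle 2R,3R,4S) with top O3 carrying Si(i-Pr)2–O–SiEt3
Conditions: Et3SiH (5 equiv), Me3SiOTf (0.2 equiv), CH2Cl2, −78 → −40 °C
Reagents that add atoms: triethylsilane, CC[SiH](CC)CC
Why: Ionic hydrogenation of a mixed ketal in which silyl-assisted departure of the bridging silanolate oxygen gives the 2-aryl oxocarbenium ion and Et3SiH delivers hydride on the face anti to the cis 3-OBn and 4-aryl groups, so the 2-aryl group ends cis to both (middle C2 R) and the released silicon is capped as a triethylsilyl disiloxane on top O3.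

Step 24
Reactants: 36 all-cis middle flavan with top O3 carrying Si(i-Pr)2–O–SiEt3
Product: 37 tetradeca-O-benzyl trimer with free top 3-OH
Conditions: Bu4NF, THF, rt
Reagents that add atoms: none
Why: Fluoride cleavage of both Si–O bonds of the disiloxane-capped silyl ether frees the top 3-OH while the fourteen benzyl ethers stay intact.

Step 25
Reactants: 37 tetradeca-O-benzyl trimer with free top 3-OH
Product: 38 target CNP0115797.2
Conditions: H2 (1 atm), Pd(OH)2/C, THF–MeOH–H2O, rt; filtration and lyophilisation under argon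
Reagents that add atoms: none
Why: Catalytic hydrogenolysis of all fourteen benzyl ethers over Pd(OH)2/C, conditions under which the diarylmethine interflavan bonds and the benzylic C2–O1 bonds of flavans are known to survive in procyanidin chemistry.

**Compound list**

1 | (+)-dihydrorobinetin, (2R,3R) | Oc1ccc2c(c1)O[C@H](c1cc(O)c(O)c(O)c1)[C@@H](O)C2=O | starting material
2 | (2R,3R)-7-benzyloxy-3-hydroxy-2-Ar-chroman-4-one | C(c1ccccc1)Oc1ccc2c(c1)O[C@H](c1cc(OCc3ccccc3)c(OCc3ccccc3)c(OCc3ccccc3)c1)[C@@H](O)C2=O | intermediate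
3 | (2R,3S,4R)-7-benzyloxy-2-Ar-chromane-3,4-diol (main C4 epimer) | C(c1ccccc1)Oc1ccc2c(c1)O[C@H](c1cc(OCc3ccccc3)c(OCc3ccccc3)c(OCc3ccccc3)c1)[C@@H](O)[C@@H]2O | intermediate
4 | (2R,3S,4R)-7-benzyloxy-4-methoxy-2-Ar-chroman-3-ol (main C4 epimer) | C(c1ccccc1)Oc1ccc2c(c1)O[C@H](c1cc(OCc3ccccc3)c(OCc3ccccc3)c(OCc3ccccc3)c1)[C@@H](O)[C@@H]2OC | intermediate
5 | (2R,4R)-7-benzyloxy-4-methoxy-2-Ar-chroman-3-one | C(c1ccccc1)Oc1ccc2c(c1)O[C@H](c1cc(OCc3ccccc3)c(OCc3ccccc3)c(OCc3ccccc3)c1)C(=O)[C@@H]2OC | intermediate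
6 | (2R,3R,4R)-7-benzyloxy-4-methoxy-2-Ar-chroman-3-ol (2,3-cis) | C(c1ccccc1)Oc1ccc2c(c1)O[C@H](c1cc(OCc3ccccc3)c(OCc3ccccc3)c(OCc3ccccc3)c1)[C@H](O)[C@@H]2OC | intermediate
7 | 3-O-TBS ether of 6 | C(c1ccccc1)Oc1ccc2c(c1)O[C@H](c1cc(OCc3ccccc3)c(OCc3ccccc3)c(OCc3ccccc3)c1)[C@H](O[Si](C)(C)C(C)(C)C)[C@@H]2OC | intermediate
8 | cyclohexane-1,3-dione | O=C1CCCC(=O)C1 | starting material
9 | 2-(top flavan-4-yl)cyclohexane-1,3-dione (3-OTBS, 3,4-trans) | C(c1ccccc1)Oc1ccc2c(c1)O[C@H](c1cc(OCc3ccccc3)c(OCc3ccccc3)c(OCc3ccccc3)c1)[C@H](O[Si](C)(C)C(C)(C)C)[C@H]2C1C(=O)CCCC1=O | intermediate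
10 | 3-benzyloxy-2-(top flavan-4-yl)cyclohex-2-en-1-one (3-OTBS) | C(c1ccccc1)Oc1ccc2c(c1)O[C@H](c1cc(OCc3ccccc3)c(OCc3ccccc3)c(OCc3ccccc3)c1)[C@H](O[Si](C)(C)C(C)(C)C)[C@H]2C1=C(OCc3ccccc3)CCCC1=O | intermediate
11 | 3-benzyloxy-2-(top flavan-4-yl)cyclohexa-2,5-dien-1-one (3-OTBS; formed in the flask) | C(c1ccccc1)Oc1ccc2c(c1)O[C@H](c1cc(OCc3ccccc3)c(OCc3ccccc3)c(OCc3ccccc3)c1)[C@H](O[Si](C)(C)C(C)(C)C)[C@H]2C1=C(OCc3ccccc3)CC=CC1=O | intermediate
12 | 3-benzyloxy-2-(top flavan-4-yl)phenol (3-OTBS) | C(c1ccccc1)Oc1ccc2c(c1)O[C@H](c1cc(OCc3ccccc3)c(OCc3ccccc3)c(OCc3ccccc3)c1)[C@H](O[Si](C)(C)C(C)(C)C)[C@H]2c1c(OCc3ccccc3)cccc1O | intermediate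
13 | paraformaldehyde (formaldehyde source) | C=O | starting material
14 | 4-benzyloxy-2-hydroxy-3-(top flavan-4-yl)benzaldehyde (3-OTBS) | C(c1ccccc1)Oc1ccc2c(c1)O[C@H](c1cc(OCc3ccccc3)c(OCc3ccccc3)c(OCc3ccccc3)c1)[C@H](O[Si](C)(C)C(C)(C)C)[C@H]2c1c(OCc3ccccc3)ccc(C=O)c1O | intermediate
15 | 4-benzyloxy-2-hydroxy-3-(top flavan-4-yl)benzaldehyde (top 3-OH free) | C(c1ccccc1)Oc1ccc2c(c1)O[C@H](c1cc(OCc3ccccc3)c(OCc3ccccc3)c(OCc3ccccc3)c1)[C@H](O)[C@H]2c1c(OCc3ccccc3)ccc(C=O)c1O | intermediate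
16 | tert-butyl aryl carbonate of 15 (O-Boc salicylaldehyde, top 3-OH free) | C(c1ccccc1)Oc1ccc2c(c1)O[C@H](c1cc(OCc3ccccc3)c(OCc3ccccc3)c(OCc3ccccc3)c1)[C@H](O)[C@H]2c1c(OCc3ccccc3)ccc(C=O)c1OC(=O)OC(C)(C)C | intermediate
17 | 5-bromo-1,2,3-trimethoxybenzene | COc1cc(Br)cc(OC)c1OC | starting material
18 | 5-bromobenzene-1,2,3-triol | Oc1cc(Br)cc(O)c1O | intermediate
19 | 5-bromo-1,2,3-tris(benzyloxy)benzene | Brc1cc(OCc2ccccc2)c(OCc2ccccc2)c(OCc2ccccc2)c1 | intermediate
20 | benzyloxyacetyl chloride | O=C(Cl)COCc1ccccc1 | starting material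
21 | 2-benzyloxy-N-methoxy-N-methylacetamide | CON(C)C(=O)COCc1ccccc1 | intermediate
22 | 3,4,5-tris(benzyloxy)phenyllithium (formed in the flask) | [Li]c1cc(OCc2ccccc2)c(OCc2ccccc2)c(OCc2ccccc2)c1 | intermediate
23 | 2-benzyloxy-1-Ar-ethanone | O=C(COCc1ccccc1)c1cc(OCc2ccccc2)c(OCc2ccccc2)c(OCc2ccccc2)c1 | intermediate
24 | lithium (Z)-enolate of 23 (formed in the flask) | [Li]O/C(c1cc(OCc2ccccc2)c(OCc2ccccc2)c(OCc2ccccc2)c1)=C\OCc1ccccc1 | intermediate
25 | (Z)-2-benzyloxy-1-Ar-ethenyl chlorodiisopropylsilyl ether | Cl[Si](C(C)C)(C(C)C)O/C(c1cc(OCc2ccccc2)c(OCc2ccccc2)c(OCc2ccccc2)c1)=C\OCc1ccccc1 | intermediate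
26 | tethered precursor: 16 with top O3–Si(i-Pr)2–O–C(Ar)=CH(OBn), Z | C(c1ccccc1)Oc1ccc2c(c1)O[C@H](c1cc(OCc3ccccc3)c(OCc3ccccc3)c(OCc3ccccc3)c1)[C@H](O[Si](C(C)C)(C(C)C)O/C(c1cc(OCc3ccccc3)c(OCc3ccccc3)c(OCc3ccccc3)c1)=C\OCc1ccccc1)[C@H]2c1c(OCc3ccccc3)ccc(C=O)c1OC(=O)OC(C)(C)C | intermediate
27 | (−)-epicatechin, (2R,3R) | Oc1cc(O)c2c(c1)O[C@H](c1ccc(O)c(O)c1)[C@H](O)C2 | starting material
28 | 5,7,3',4'-tetra-O-benzylepicatechin | C(c1ccccc1)Oc1cc(OCc3ccccc3)c2c(c1)O[C@H](c1ccc(OCc3ccccc3)c(OCc3ccccc3)c1)[C@H](O)C2 | intermediate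
29 | 8-bromo-5,7,3',4'-tetra-O-benzylepicatechin | Brc1c(OCc3ccccc3)cc(OCc3ccccc3)c2c1O[C@H](c1ccc(OCc3ccccc3)c(OCc3ccccc3)c1)[C@H](O)C2 | intermediate
30 | 8-bromo-3,5,7,3',4'-penta-O-benzylepicatechin | Brc1c(OCc3ccccc3)cc(OCc3ccccc3)c2c1O[C@H](c1ccc(OCc3ccccc3)c(OCc3ccccc3)c1)[C@H](OCc1ccccc1)C2 | intermediate
31 | 8-lithio-3,5,7,3',4'-penta-O-benzylepicatechin (formed in the flask) | [Li]c1c(OCc3ccccc3)cc(OCc3ccccc3)c2c1O[C@H](c1ccc(OCc3ccccc3)c(OCc3ccccc3)c1)[C@H](OCc1ccccc1)C2 | intermediate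
32 | lithium carbinolate from addition of 31 to the aldehyde of 26 (carbinol epimers; formed in the flask) | C(c1ccccc1)Oc1ccc2c(c1)O[C@H](c1cc(OCc3ccccc3)c(OCc3ccccc3)c(OCc3ccccc3)c1)[C@H](O[Si](C(C)C)(C(C)C)O/C(c1cc(OCc3ccccc3)c(OCc3ccccc3)c(OCc3ccccc3)c1)=C\OCc1ccccc1)[C@H]2c1c(OCc3ccccc3)ccc(C(O[Li])c4c(OCc3ccccc3)cc(OCc3ccccc3)c5c4O[C@H](c4ccc(OCc3ccccc3)c(OCc3ccccc3)c4)[C@H](OCc4ccccc4)C5)c1OC(=O)OC(C)(C)C | intermediate
33 | lithium phenoxide with the Boc group shifted to the carbinol oxygen (formed in the flask) | C(c1ccccc1)Oc1ccc2c(c1)O[C@H](c1cc(OCc3ccccc3)c(OCc3ccccc3)c(OCc3ccccc3)c1)[C@H](O[Si](C(C)C)(C(C)C)O/C(c1cc(OCc3ccccc3)c(OCc3ccccc3)c(OCc3ccccc3)c1)=C\OCc1ccccc1)[C@H]2c1c(OCc3ccccc3)ccc(C(OC(=O)OC(C)(C)C)c4c(OCc3ccccc3)cc(OCc3ccccc3)c5c4O[C@H](c4ccc(OCc3ccccc3)c(OCc3ccccc3)c4)[C@H](OCc4ccccc4)C5)c1O[Li] | intermediate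
34 | E-o-quinone methide of middle ring A, tether intact (formed in the flask) | C(c1ccccc1)Oc1ccc2c(c1)O[C@H](c1cc(OCc3ccccc3)c(OCc3ccccc3)c(OCc3ccccc3)c1)[C@H](O[Si](C(C)C)(C(C)C)O/C(c1cc(OCc3ccccc3)c(OCc3ccccc3)c(OCc3ccccc3)c1)=C\OCc1ccccc1)[C@H]2C1=C(OCc3ccccc3)C=C/C(=C\c4c(OCc3ccccc3)cc(OCc3ccccc3)c5c4O[C@H](c4ccc(OCc3ccccc3)c(OCc3ccccc3)c4)[C@H](OCc4ccccc4)C5)C1=O | intermediate
35 | bridged silaketal cycloadduct (nine-membered Si ring from top O3 to middle C2; 2-O–Si, 3-OBn and 4-aryl mutually cis; middle C4 S) | C(c1ccccc1)Oc1ccc2c(c1)O[C@H](c1cc(OCc3ccccc3)c(OCc3ccccc3)c(OCc3ccccc3)c1)[C@H](O[Si]4(C(C)C)C(C)C)[C@H]2c1c(OCc3ccccc3)ccc2c1O[C@@](O4)(c1cc(OCc3ccccc3)c(OCc3ccccc3)c(OCc3ccccc3)c1)[C@H](OCc1ccccc1)[C@@H]2c1c(OCc3ccccc3)cc(OCc3ccccc3)c2c1O[C@H](c1ccc(OCc3ccccc3)c(OCc3ccccc3)c1)[C@H](OCc1ccccc1)C2 | intermediate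
36 | benzylated trimer with all-cis middle unit (2R,3R,4S), top O3 carrying Si(i-Pr)2–O–SiEt3 | C(c1ccccc1)Oc1ccc2c(c1)O[C@H](c1cc(OCc3ccccc3)c(OCc3ccccc3)c(OCc3ccccc3)c1)[C@H](O[Si](C(C)C)(C(C)C)O[Si](CC)(CC)CC)[C@H]2c1c(OCc3ccccc3)ccc2c1O[C@H](c1cc(OCc3ccccc3)c(OCc3ccccc3)c(OCc3ccccc3)c1)[C@H](OCc1ccccc1)[C@@H]2c1c(OCc3ccccc3)cc(OCc3ccccc3)c2c1O[C@H](c1ccc(OCc3ccccc3)c(OCc3ccccc3)c1)[C@H](OCc1ccccc1)C2 | intermediate
37 | tetradeca-O-benzyl trimer with free top 3-OH | C(c1ccccc1)Oc1ccc2c(c1)O[C@H](c1cc(OCc3ccccc3)c(OCc3ccccc3)c(OCc3ccccc3)c1)[C@H](O)[C@H]2c1c(OCc3ccccc3)ccc2c1O[C@H](c1cc(OCc3ccccc3)c(OCc3ccccc3)c(OCc3ccccc3)c1)[C@H](OCc1ccccc1)[C@@H]2c1c(OCc3ccccc3)cc(OCc3ccccc3)c2c1O[C@H](c1ccc(OCc3ccccc3)c(OCc3ccccc3)c1)[C@H](OCc1ccccc1)C2 | intermediate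
38 | CNP0115797.2 | Oc1ccc2c(c1)O[C@H](c1cc(O)c(O)c(O)c1)[C@H](O)[C@H]2c1c(O)ccc2c1O[C@H](c1cc(O)c(O)c(O)c1)[C@H](O)[C@@H]2c1c(O)cc(O)c2c1O[C@H](c1ccc(O)c(O)c1)[C@H](O)C2 | target

**Step count**

Total step count: 25. Longest linear sequence: 17 steps (steps 1–12, 18, 22–25).

**Steps most likely to fail**

Step 22 (proposed new method).
- What may go wrong: the quinone methide may be consumed before the tether delivers the enol ether (self-dimerisation, 1,4-addition of tert-butoxide or residual aryllithium). The Boc shift may stall at the alkoxide, or the eleven-membered first bond formation may be too slow and erode facial and endo control.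
- Fallback (known, untethered, acid-triggered chemistry), setting out from aldehyde 14, bromide 30 and ketone 23: the phenol of 14 is deprotonated with NaH and aryllithium 31 (from 30) is added to the aldehyde to give the o-hydroxybenzhydrol F1. Ketone 23 is converted with LiN(SiMe3)2 and Me3SiCl into its (Z)-trimethylsilyl enol ether F2. Catalytic Me3SiOTf in CH2Cl2 at −78 °C ionises F1 to the o-quinone methide, which F2 traps in an intermolecular [4+2]/Mukaiyama–Michael addition to give the 2-trimethylsilyloxy ketal F3. Et3SiH under the same acid reduces F3 to the 3-O-TBS trimer F4, and Bu4NF then gives 37, where the route is rejoined. Without the tether the diastereomers at middle C3/C4 would have to be separated by chromatography.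

Step 23.
- What may go wrong: ionisation of the ketal at the wrong oxygen (opening of the pyran at O1), or proton loss from C3 of the oxocarbenium ion to a 4H-chromene instead of hydride capture.
- Fallback, setting out from 35: the silicon bridge is cut first with HF·pyridine in THF to give the lactol F5 (2-hydroxyflavan, in equilibrium with its ring-opened keto phenol). In F5 the only ionisable group at C2 is the hydroxyl, and a ring-opened form recloses through the phenol. Classical lactol-to-flavan ionic hydrogenation (Et3SiH, CF3CO2H, CH2Cl2, −20 °C) then gives 37 directly. The acidic fluoride source is chosen so that the α-benzyloxy ketone form is not epimerised at C3.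

Step 18.
- What may go wrong: slow silylation of the hindered axial 3-OH by a hindered chlorosilane, giving the neighbouring aryl carbonate time to migrate to O3 or be cleaved by the amine, and hydrolysis of the silyl enol ether.
- Fallback, setting out from diol 15 and chlorosilane 25, with tethering and carbonate formation in reverse order: 15 is deprotonated twice with KN(SiMe3)2 (2 equiv, THF, −78 °C) to the dipotassium salt F6. Its alkoxide, far more nucleophilic than the aldehyde-conjugated phenoxide, is silylated by 25 to give the tethered potassium phenoxide F7. Boc2O added to the same flask caps the phenoxide and gives 26, where the route is rejoined; no intermediate then has a free 3-OH beside the carbonate.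

Further compounds
F1 | step 22 | o-hydroxybenzhydrol from 14 and 31 (3-OTBS, carbinol epimers) | C(c1ccccc1)Oc1ccc2c(c1)O[C@H](c1cc(OCc3ccccc3)c(OCc3ccccc3)c(OCc3ccccc3)c1)[C@H](O[Si](C)(C)C(C)(C)C)[C@H]2c1c(OCc3ccccc3)ccc(C(O)c4c(OCc3ccccc3)cc(OCc3ccccc3)c5c4O[C@H](c4ccc(OCc3ccccc3)c(OCc3ccccc3)c4)[C@H](OCc4ccccc4)C5)c1O
F2 | step 22 | (Z)-2-benzyloxy-1-Ar-ethenyl trimethylsilyl ether | C[Si](C)(C)O/C(c1cc(OCc2ccccc2)c(OCc2ccccc2)c(OCc2ccccc2)c1)=C\OCc1ccccc1
F3 | step 22 | 2-trimethylsilyloxy ketal of the middle pyran (top 3-OTBS; 2-O–Si, 3-OBn and 4-aryl cis) | C(c1ccccc1)Oc1ccc2c(c1)O[C@H](c1cc(OCc3ccccc3)c(OCc3ccccc3)c(OCc3ccccc3)c1)[C@H](O[Si](C)(C)C(C)(C)C)[C@H]2c1c(OCc3ccccc3)ccc2c1O[C@@](O[Si](C)(C)C)(c1cc(OCc3ccccc3)c(OCc3ccccc3)c(OCc3ccccc3)c1)[C@H](OCc1ccccc1)[C@@H]2c1c(OCc3ccccc3)cc(OCc3ccccc3)c2c1O[C@H](c1ccc(OCc3ccccc3)c(OCc3ccccc3)c1)[C@H](OCc1ccccc1)C2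
F4 | step 22 | tetradeca-O-benzyl trimer with top 3-OTBS | C(c1ccccc1)Oc1ccc2c(c1)O[C@H](c1cc(OCc3ccccc3)c(OCc3ccccc3)c(OCc3ccccc3)c1)[C@H](O[Si](C)(C)C(C)(C)C)[C@H]2c1c(OCc3ccccc3)ccc2c1O[C@H](c1cc(OCc3ccccc3)c(OCc3ccccc3)c(OCc3ccccc3)c1)[C@H](OCc1ccccc1)[C@@H]2c1c(OCc3ccccc3)cc(OCc3ccccc3)c2c1O[C@H](c1ccc(OCc3ccccc3)c(OCc3ccccc3)c1)[C@H](OCc1ccccc1)C2
F5 | step 23 | lactol of the middle pyran (2-hydroxyflavan, 2-OH cis to 3-OBn, top 3-OH free) | C(c1ccccc1)Oc1ccc2c(c1)O[C@H](c1cc(OCc3ccccc3)c(OCc3ccccc3)c(OCc3ccccc3)c1)[C@H](O)[C@H]2c1c(OCc3ccccc3)ccc2c1O[C@@](O)(c1cc(OCc3ccccc3)c(OCc3ccccc3)c(OCc3ccccc3)c1)[C@H](OCc1ccccc1)[C@@H]2c1c(OCc3ccccc3)cc(OCc3ccccc3)c2c1O[C@H](c1ccc(OCc3ccccc3)c(OCc3ccccc3)c1)[C@H](OCc1ccccc1)C2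
F6 | step 18 | dipotassium salt of diol 15 | C(c1ccccc1)Oc1ccc2c(c1)O[C@H](c1cc(OCc3ccccc3)c(OCc3ccccc3)c(OCc3ccccc3)c1)[C@H](O[K])[C@H]2c1c(OCc3ccccc3)ccc(C=O)c1O[K]
F7 | step 18 | tethered potassium phenoxide (26 without the Boc group) | C(c1ccccc1)Oc1ccc2c(c1)O[C@H](c1cc(OCc3ccccc3)c(OCc3ccccc3)c(OCc3ccccc3)c1)[C@H](O[Si](C(C)C)(C(C)C)O/C(c1cc(OCc3ccccc3)c(OCc3ccccc3)c(OCc3ccccc3)c1)=C\OCc1ccccc1)[C@H]2c1c(OCc3ccccc3)ccc(C=O)c1O[K]
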